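In a one-step world each X consumes one D, and Sunday's 1.05 equiv of X would cover the D charged; but that flask, the one asked about, holds D near 27.7% from 25.0 min on.

| setting | Sunday's | Monday's | flask |
|---|---|---|---|
| D | 0.010 M | 0.0067 M | 0.010 M |
| X | 1.05 equiv | 1.05 equiv | 1.05 equiv |
| remark | the very flask that is asked about, followed so far | run made earlier |  |
| time |  |  | 2.0 h |

- Sunday's (time / min: E / %, D / %): 25.0: 23.3, 28.2; 50.0: 22.9, 27.8; 80.0: 23.0, 27.2; 90.0: 23.5, 27.2; 120: 23.5, 27.7
- Monday's (time / min: E / %, D / %): 2.00: 2.3, 74.5; 4.00: 5.8, 60.5; 8.00: 12.3, 44.7; 12.0: 16.3, 37.7; 25.0: 21.8, 29.8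

(readings scatter by 0.3 percentage points)

- E, in percent of the D first charged, at 2.0 h
- what to do for the largest gain in E; "none" if nothing gains more than 2 percentage points (grey / teal / amber / ochre / none)
- E present, with what was taken out counted in, in percent of the D first charged, after amber
- E present, with what was taken out counted in, in percent of the D first charged, after ochre

- grey: at 2.0 h take out 90% of the E then present, then wait 2.0 h
- teal: change nothing and wait 2.0 h more
- amber: at 2.0 h add X, 50.0% of the amount charged, then wait 2.0 h
- ochre: at 2.0 h add D, 50.0% of the amount charged, then wait 2.0 h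

- removed E is counted in
- reactions considered so far: D + X -> Q; X + Q -> E; X + E -> L
- additions bring no volume worth counting

The listed steps make X pay again for each further adduct: a Q costs one X, an E two, an L three. So Monday's first reading, with L neglected, gives 1.09 for the price, the X spent per D consumed. But Sunday's last reading, taking the whole charge of X as spent, puts the price at 1.45, so the flask stops with D unconsumed and X as limiting reagent. The reckoning here therefore takes the mean of Sunday's E readings for now, 23.2%, and looks to amber, the option that brings X.

The forecast gives 23.3% now, amber as best, 39% after amber and 23.3% after ochre, holding that “Teal, grey and ochre supply no X”.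

The flask gives 23.1% now, amber as best with a gain of 14 percentage points, 37.2% after amber and 23.1% after ochre.

    D + X → Q (k = 0.402 M⁻¹ s⁻¹)
    X + Q → E (k = 0.268 M⁻¹ s⁻¹)
    X + E → L (k = 0.155 M⁻¹ s⁻¹)

The flask has come to rest: X stands at 0% of its charge at 120 min, having fallen under a fiftieth by 22.0 min. At 1200 min E still reads 23.1%, D 27.7% and Q 44.4%, so ten times the time changes nothing. The flask's price at rest, with the whole charge of X counted as spent, stays 1.45. The forecast's amber figure stands 1.8 points above the flask's.

A neighbour charged with 0.260 equiv of X should, at the price of 1.09, consume 0.239 equiv of D and make 0.0215 equiv of E. At 120 min it holds D 76.2% and E 2.05%.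

All runs were computed for substances that don't exist, noise included.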